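## Structural features

Atoms are numbered in the order in which they appear in the target SMILES (C1 … O25). The carbon skeleton is a bicyclo[9.3.1]pentadecane: cyclohexene ring A (C2, C3, C4, C6, C7, C14) shares C6, C7 and C14 with a twelve-membered carbocycle (C6, C7, C14, C13, C12, C10, C16, C18, C19, C20, C23, C24). O9 links C8 on C7 to C10, so that an oxepane (C7, C8, O9, C10, C12, C13, C14) is fused to ring A along C7–C14. The seven stereocentres form three adjacent pairs plus one: C2 (S) next to the all-carbon quaternary C14 (R) with the methyls C1 and C15 cis, the tertiary ether carbon C10 (S) next to the carbinol C16 (R), the cis-epoxide C20 (R)/C23 (R), and the C4 carbinol (R) on the same face of ring A as both methyls. The fragile groups are the α,β-epoxy ketone at C24 (cross-conjugated with the tetrasubstituted C6=C7), the allylic C4 alcohol, and the C16 hydroxyl, which under acid can reach the epoxide carbon C20 through a five-membered transition state. The real difficulty is the congested array C2–C14–C7–C6 (a quaternary carbon between a tertiary centre and a tetrasubstituted bridgehead alkene that carries the acyl carbon C24), the closure of the large ring at that alkene, and the need to relate three remote stereochemical domains by absolute control. With C4 at the ketone level, ring A is a 4,4,5-trisubstituted 3-(oxymethyl)cyclohex-2-enone in which C14 sits between the enone carbon C7 and the carbonyl-level carbon C13, and C2–C3–C4–C6 is a pentenone unit. That is the retron of a Michael–aldol annulation forming C14–C2 and C6=C7 and setting C2 and C14 together.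

## Logic of the disconnections

**37 ⇒ 36 ⇒ 35.** No skeletal bond is cut; the two O–Si bonds and the C24 oxidation level are adjusted. The epoxy ketone and the free C16 hydroxyl are allowed to coexist only in the last compound. This reduces the problem to 35, a carbinol with no sensitive carbonyl. The forward steps must be non-acidic: a buffered oxidation and buffered fluoride.

**35 ⇒ 34.** The C6–C24 bond is cut. It is the one carbon–carbon bond of the large ring that joins an sp2 ring-A carbon to a carbonyl-level carbon, so it can be made by alkenyl-metal addition to an aldehyde. The gain is the open-chain 34, in which every stereocentre is set before the ring is closed. The demand is an alkenyl metal at the hindered C6 that tolerates an epoxy aldehyde and adds only to the aldehyde, at high dilution.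

**34 ⇒ 33 ⇒ 32.** The two C–O bonds of the C20/C23 epoxide and the C24 aldehyde level are removed, giving the Z-allylic alcohol 32. A primary allylic alcohol allows epoxidation with absolute control and with selectivity for that alkene only. The demand is that the C16 hydroxyl be capped beforehand (hence 31), otherwise it would open the new epoxide.

**32 ⇒ 31 ⇒ 30 ⇒ 29.** The ester and silyl groups are adjusted and the C4–H bond is removed, giving the ketone 29. The ketone is what the annulation delivers and what activates C6 for iodination. The forward reduction must be 1,2-selective and deliver hydride to the face opposite the C15 methyl.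

**29 ⇒ 28 ⇒ 27 ⇒ 26.** The O9–C10 bond is cut and the C10/C16 oxygens are traced to one E-alkene. Opening an epoxide at its tertiary carbon in the exo mode closes the oxepane and creates both stereocentres from one reagent-controlled epoxidation. One ring and two stereocentres disappear. The demands are inversion at C10 without cation scrambling, epoxidation of C10=C16 in preference to C20=C23, and ring closure before the second epoxide exists.

**26 ⇒ 25.** The C6–I bond is cut. The α-position of the enone is the only handle on C6, and the halide must be absent during the palladium coupling that precedes it. The forward iodination must spare two isolated alkenes.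

**25 ⇒ 24 ⇒ 12 + 22.** The C12–C10 bond is cut (sp3–sp2 coupling). This splits the molecule into ring A and a ten-carbon chain, and the E geometry of C10=C16 is carried by the iodide 22. The demand is a hydroboration of the vinyl group in a ketone-containing substrate; this is met by letting the borane reduce the ketone and re-oxidising afterwards.

**22 ⇒ 20 ⇒ 16 + 18; 16 ⇒ 15 ⇒ 13; 18 ⇒ 17.** The C10–I bond and the C19–C20 bond are cut. Each trisubstituted alkene then comes from a stereospecific hydrometalation of an alkyne (anti for Z, syn for E). The chain is reduced to two commercial alkynols, 13 and 17.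

**12 ⇒ 11 ⇒ 10 ⇒ 9.** The C12=C13 bond is cut and C13 returned to the ester level. C13 leaves the annulation as an ester, and a vinyl group is the shortest link to the coupling. The demand is olefination of an aldehyde in the presence of the enone.

**9 ⇒ 5 + 6.** The C14–C2 bond and the C6=C7 bond are cut (the key step). Ring A, both ring stereocentres, the C4 oxygen, the free C6–H, the C8 oxygen and the C13 carbon all come from two acyclic partners. The demand is catalyst control of both new centres and the correct aldol direction.

**5 ⇒ 3 + 4; 3 ⇒ 1 + 2.** The C14–C15 bond and the O–C8 ether bond are cut, leading to commercial materials. The forward steps must alkylate once at carbon and etherify only at the chloromethyl carbon.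

## Other disconnections considered

**Alternative 1:** The cut is C13–C14, the last bond of both the oxepane and the twelve-membered carbocycle. In the forward step the phenol A1 would be deprotonated with KOt-Bu, and the phenolate would attack the bromide through its para carbon C14, dearomatising to the cross-conjugated dienone A2. A1 has an aromatic ring A whose ortho carbons C6 and C7 are bridged by the eleven-membered ether chain C8–O9–C10–C16…C24, with the C12–C13 bromoethyl arm on C10. A2 contains three rings (ring A, oxepane, carbocycle); "bicyclic" describes only its carbocyclic core.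
- In its favour: ring A comes from a simple arene, the large ring is first closed as a less strained benzo-fused ether, and one step creates the quaternary centre and two rings.
- Against it here: O-alkylation and ortho attack compete with attack at a methyl-bearing para carbon through a seven-membered transition state. The face of attack is decided only by the chain stereocentres. C2 is still sp2 in A2, so the cis relation of C1 and C15 would depend on a later face-selective reduction of C2=C3 without catalyst control.
- Comparison: in ring-forming economy this alternative is the better plan (two rings and the quaternary centre in one step, against separate oxepane closure and macrocyclisation). It is equal to the chosen plan in needing late redox work at C4 and C24. It is weaker on structure and mechanism, because the chosen annulation fixes C2 and C14 together under catalyst control at the outset.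

**Alternative 2:** The cuts are C1–C2 and C13–C14 on a preformed six-membered ring. In the forward step Cu(OTf)2 with a chiral phosphoramidite ligand would transfer a methyl group from trimethylaluminium A4 to the β-carbon of 2-methylcyclohex-2-en-1-one A3, and the resulting aluminium enolate would be allylated at C14 with 3-iodoprop-1-ene A5 to give (2R,3S)-2-allyl-2,3-dimethylcyclohexanone A6.
- In its favour: the enone A3, the methyl source A4 and the allyl iodide A5 are all commercial. Trapping an enolate anti to the new β-substituent gives the cis-methyl relation intrinsically. The allyl group of A6 is a direct precursor of the C13–C12 arm, which is better than the chosen plan, where the ester needs three steps to become a vinyl group.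
- Against it here: aluminium enolates react poorly with allyl halides such as A5 and may need activation or a detour through an enol silane. A6 has a C7 ketone but no C8 carbon, no oxygen at C4 and no C6=C7 alkene, so each must be added by further steps.
- Comparison: on mechanism and availability of materials the alternative is at least the equal of the chosen key step. On structure it is weaker, because the annulation product 9 already carries the C4 carbonyl, a free C6–H, the C8 oxygen and C13. Overall step economy is therefore expected to favour the chosen plan.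

**Alternative 3:** The cuts are C6–C24 and C7–C8, made together. In the forward step the ring-A enone A7 (C6–H, C7–H, silyloxyethyl arm on C14) would be irradiated with 1,3-dioxol-2-one A8 to give the cis-fused cyclobutane carbonate A9. Carbonate hydrolysis and glycol cleavage would later expose C24 and C8 as carbonyl carbons.
- In its favour: both missing carbons arrive oxygenated in one step, regiochemistry is not an issue because A8 is symmetric, and C6 is acylated without the iodination and alkenyl-metal chemistry of the chosen route. On this last point it is the better plan.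
- Against it here: the two formyl groups released from the cyclobutane of A9 must be told apart, C6=C7 must be restored by oxidation, and the face of addition next to the quaternary C14 has little bias. A7 itself still needs an enantioselective synthesis of C2/C14, so the stereochemical core is not addressed.
- Comparison: in bonds per step it equals the chosen key step (two C–C bonds, one ring). In redox economy and stereochemical content it is weaker. The photochemical mechanism adds a scale constraint that the amine-catalysed annulation does not have.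

Key step: step 3

Assumption: one of the two pseudoenantiomeric primary amines (quinidine- or quinine-derived) is taken to give the (2S,14R) series drawn; a calibration run settles the choice.

Remark on the precursor: the C8 oxygen is carried as a 4-methoxybenzyl ether in preference to a plain benzyl ether. A benzyl ether could later be removed only by hydrogenolysis or dissolving metal, and neither is compatible with the alkenyl iodide, the alkenes and the epoxide. The skeletons of both annulation partners are unchanged. In target numbering, C2 is the β-carbon of the enone (C-4 of pent-3-en-2-one).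

## Route

Step 1
Reactants: 1 methyl 4-chloro-3-oxobutanoate; 2 (4-methoxyphenyl)methanol
Product: 3 methyl 4-[(4-methoxybenzyl)oxy]-3-oxobutanoate
Conditions: NaH (2.2 equiv), THF, 0 → 25 °C; aq. NH4Cl
Reagents that add atoms: none
Why: Williamson etherification of an α-chloro ketone; the first equivalent of NaH stores the keto ester as its sodium enolate, so the alkoxide of 2 attacks only the chloromethyl carbon (C8).

Step 2
Reactants: 3 methyl 4-[(4-methoxybenzyl)oxy]-3-oxobutanoate; 4 iodomethane
Product: 5 methyl 4-[(4-methoxybenzyl)oxy]-2-methyl-3-oxobutanoate (racemic)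
Conditions: K2CO3, acetone, 25 °C
Reagents that add atoms: iodomethane (compound 4), CI
Why: C-alkylation of a β-keto ester enolate; the doubly activated C14–H is far more acidic than the C8 hydrogens and one equivalent of the soft electrophile limits dialkylation. The new centre is labile and need not be controlled.

Step 3
Reactants: 5 methyl 4-[(4-methoxybenzyl)oxy]-2-methyl-3-oxobutanoate; 6 (E)-pent-3-en-2-one
Product: 9 methyl (1R,6S)-2-{[(4-methoxybenzyl)oxy]methyl}-1,6-dimethyl-4-oxocyclohex-2-ene-1-carboxylate, via Michael adduct 7 (not isolated), via ketol 8 (not isolated)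
Conditions: 9-amino-9-deoxy-epi-quinidine or 9-amino-9-deoxy-epi-quinine (20 mol %; a single pseudoenantiomer, chosen for the (1R,6S)-enone 9), CF3CO2H (40 mol %), toluene, 25 → 50 °C
Reagents that add atoms: none
Why: The primary amine condenses with 6 to an iminium ion, and the enol of 5, held by hydrogen bonding to the protonated quinuclidine, adds to the enone β-carbon (future C2) to form C14–C2 and give 7. The amine then forms the enamine on the methyl side of the C4 ketone, which adds to the C7 ketone (activated by the α-alkoxy group and the ester) and dehydrates by E1cB to 9. The closest known reaction type is the amine-salt-catalysed asymmetric Robinson annulation of α-substituted β-keto esters with α,β-unsaturated ketones. Ring A closes by a 6-(enolendo)-exo-trig aldol followed by loss of water. C2 is set by the face of the E-iminium ion that the catalyst leaves open (attack on the Si face of the β-carbon). C14 is set by the orientation in which the catalyst-bound enol meets that face, which places C15 cis to C1. The step needs the aldol to run from C6 onto C7 and not from C8 onto C4: the enamine forms only at the unhindered C4 ketone, while the C7 ketone next to the quaternary centre acts as the electrophile, and dehydration can only give C6=C7 because C14 has no hydrogen. Neither new centre can epimerise afterwards (C14 is quaternary, C2 is β to the carbonyl).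

Step 4
Reactants: 9 methyl (1R,6S)-2-{[(4-methoxybenzyl)oxy]methyl}-1,6-dimethyl-4-oxocyclohex-2-ene-1-carboxylate
Product: 10 (4R,5S)-4-(hydroxymethyl)-3-{[(4-methoxybenzyl)oxy]methyl}-4,5-dimethylcyclohex-2-en-1-ol (C1 epimers)
Conditions: i-Bu2AlH (5 equiv), CH2Cl2, −78 → 0 °C; aq. KNaC4H4O6
Reagents that add atoms: none
Why: Aluminium hydride reduction of the hindered ester to the neopentyl alcohol and 1,2-reduction of the enone; the C4 configuration is irrelevant because C4 is re-oxidised in step 5.

Step 5
Reactants: 10 (4R,5S)-4-(hydroxymethyl)-3-{[(4-methoxybenzyl)oxy]methyl}-4,5-dimethylcyclohex-2-en-1-ol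
Product: 11 (1R,6S)-2-{[(4-methoxybenzyl)oxy]methyl}-1,6-dimethyl-4-oxocyclohex-2-ene-1-carbaldehyde
Conditions: Dess–Martin periodinane (3 equiv), NaHCO3, CH2Cl2, 0 → 25 °C
Reagents that add atoms: none
Why: Dess–Martin oxidation of both alcohols; the aldehyde cannot enolise (C14 is quaternary) and the buffered neutral medium avoids deformylation of this vinylogous β-dicarbonyl compound.

Step 6
Reactants: 11 (1R,6S)-2-{[(4-methoxybenzyl)oxy]methyl}-1,6-dimethyl-4-oxocyclohex-2-ene-1-carbaldehyde
Product: 12 (4R,5S)-4-ethenyl-3-{[(4-methoxybenzyl)oxy]methyl}-4,5-dimethylcyclohex-2-en-1-one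
Conditions: Ph3PCH3Br, KN(SiMe3)2, THF, 0 °C; then 11, −78 → 0 °C
Reagents that add atoms: methyltriphenylphosphonium bromide, C[P+](c1ccccc1)(c1ccccc1)c1ccccc1.[Br-]
Why: Wittig methylenation; one equivalent of the unstabilised ylide reacts with the aldehyde much faster than with the conjugated ketone at low temperature, installing C12 and leaving the enone.

Step 7
Reactants: 13 but-2-yn-1-ol
Product: 15 (Z)-3-iodobut-2-en-1-ol, via cyclic alkenylaluminate 14 (not isolated)
Conditions: NaAlH2(OCH2CH2OMe)2, THF, 0 → 25 °C; then I2, −78 → 0 °C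
Reagents that add atoms: iodine, II
Why: Hydroxyl-directed trans-hydroalumination of the propargylic alcohol places aluminium on C3 cis to the CH2O group in a five-membered aluminate; iodinolysis with retention gives the Z-iodoalkenol (future C20–C24).

Step 8
Reactants: 15 (Z)-3-iodobut-2-en-1-ol
Product: 16 (Z)-3-iodobut-2-en-1-yl 2,2-dimethylpropanoate
Conditions: t-BuCOCl, pyridine, DMAP (cat.), CH2Cl2, 0 °C
Reagents that add atoms: pivaloyl chloride, CC(C)(C)C(=O)Cl
Why: Acylation of the primary alcohol; the pivalate survives the organometallic steps and later withdraws electron density from the Z-alkene, protecting it from the dioxirane.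

Step 9
Reactants: 17 pent-3-yn-1-ol
Product: 18 5-iodopent-2-yne
Conditions: PPh3, I2, imidazole, CH2Cl2, 0 → 25 °C
Reagents that add atoms: iodine, II
Why: Appel-type iodination of a primary alcohol; the internal alkyne is inert.

Step 10
Reactants: 18 5-iodopent-2-yne; 16 (Z)-3-iodobut-2-en-1-yl 2,2-dimethylpropanoate
Product: 20 (Z)-3-methyloct-2-en-6-yn-1-yl 2,2-dimethylpropanoate, via alkylzinc iodide 19 (not isolated)
Conditions: Zn, LiCl, THF, 40 °C; then 16, Pd(PPh3)4 (3 mol %), THF, 25 °C
Reagents that add atoms: none
Why: Zinc insertion into the primary iodide and Negishi coupling form C19–C20 with retention of the Z geometry; oxidative addition of zerovalent palladium to the C–I bond outruns ionisation of the allylic ester.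

Step 11
Reactants: 20 (Z)-3-methyloct-2-en-6-yn-1-yl 2,2-dimethylpropanoate
Product: 22 (2Z,6E)-7-iodo-3-methylocta-2,6-dien-1-yl 2,2-dimethylpropanoate, via alkenylzirconocene chloride 21 (not isolated)
Conditions: Cp2Zr(H)Cl (2 equiv), THF, 25 → 45 °C; then I2, THF, 0 °C
Reagents that add atoms: iodine, II
Why: Hydrozirconation of a 2-alkyne is a syn addition, and with excess reagent zirconium settles on the less hindered methyl-bearing carbon (C10); iodinolysis with retention gives the E-2-iodoalkene. The trisubstituted alkene is not hydrozirconated.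

Step 12
Reactants: 12 (4R,5S)-4-ethenyl-3-{[(4-methoxybenzyl)oxy]methyl}-4,5-dimethylcyclohex-2-en-1-one; 22 (2Z,6E)-7-iodo-3-methylocta-2,6-dien-1-yl 2,2-dimethylpropanoate
Product: 24 (2Z,6E)-9-[(1R,6S)-4-hydroxy-2-{[(4-methoxybenzyl)oxy]methyl}-1,6-dimethylcyclohex-2-en-1-yl]-3,7-dimethylnona-2,6-dien-1-yl 2,2-dimethylpropanoate (C4 epimers), via borane borinate 23 (not isolated)
Conditions: 9-BBN (2.5 equiv), THF, 0 → 25 °C; then 22, Pd(dppf)Cl2 (5 mol %), AsPh3, Cs2CO3, DMF–H2O, 25 °C
Reagents that add atoms: none
Why: 9-BBN adds to the terminal carbon C12 of the vinyl group and also reduces the C4 ketone 1,2 to its borinate; the B-alkyl Suzuki–Miyaura coupling then forms C12–C10 with retention of the E geometry. Ring A carries no halide at this stage, and any ketone that escapes reduction converges with 24 in step 13.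

Step 13
Reactants: 24 (2Z,6E)-9-[(1R,6S)-4-hydroxy-2-{[(4-methoxybenzyl)oxy]methyl}-1,6-dimethylcyclohex-2-en-1-yl]-3,7-dimethylnona-2,6-dien-1-yl 2,2-dimethylpropanoate
Product: 25 (2Z,6E)-9-[(1R,6S)-2-{[(4-methoxybenzyl)oxy]methyl}-1,6-dimethyl-4-oxocyclohex-2-en-1-yl]-3,7-dimethylnona-2,6-dien-1-yl 2,2-dimethylpropanoate
Conditions: MnO2, CH2Cl2, 25 °C
Reagents that add atoms: none
Why: Selective oxidation of the allylic alcohol returns the enone from either C4 epimer; the ester, the ether and the isolated alkenes are untouched.

Step 14
Reactants: 25 (2Z,6E)-9-[(1R,6S)-2-{[(4-methoxybenzyl)oxy]methyl}-1,6-dimethyl-4-oxocyclohex-2-en-1-yl]-3,7-dimethylnona-2,6-dien-1-yl 2,2-dimethylpropanoate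
Product: 26 (2Z,6E)-9-[(1R,6S)-3-iodo-2-{[(4-methoxybenzyl)oxy]methyl}-1,6-dimethyl-4-oxocyclohex-2-en-1-yl]-3,7-dimethylnona-2,6-dien-1-yl 2,2-dimethylpropanoate
Conditions: I2, pyridine, DMAP (cat.), CH2Cl2, 25 °C, dark
Reagents that add atoms: iodine, II
Why: Amine-mediated α-iodination of an enone (conjugate addition of the amine or dienolisation, iodination at C6, elimination); the isolated alkenes add iodine only reversibly because no internal nucleophile (free hydroxyl) is present at this stage.

Step 15
Reactants: 26 (2Z,6E)-9-[(1R,6S)-3-iodo-2-{[(4-methoxybenzyl)oxy]methyl}-1,6-dimethyl-4-oxocyclohex-2-en-1-yl]-3,7-dimethylnona-2,6-dien-1-yl 2,2-dimethylpropanoate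
Product: 27 (10R,16R)-epoxide of 26: (Z)-5-[(2R,3R)-3-{2-[(1R,6S)-3-iodo-2-{[(4-methoxybenzyl)oxy]methyl}-1,6-dimethyl-4-oxocyclohex-2-en-1-yl]ethyl}-3-methyloxiran-2-yl]-3-methylpent-2-en-1-yl 2,2-dimethylpropanoate
Conditions: D-fructose-derived ketone catalyst of the Shi epoxidation (30 mol %), KHSO5 (as 2KHSO5·KHSO4·K2SO4), K2CO3, Bu4NHSO4, MeCN–CH2(OMe)2–aq. Na2B4O7 buffer, 0 °C
Reagents that add atoms: potassium peroxymonosulfate, [K+].[O-]S(=O)(=O)OO
Why: Shi epoxidation through a spiro dioxirane transition state; the D-fructose-derived ketone gives the (R,R) sense on E-trisubstituted alkenes, which here is (10R,16R). The Z-alkene is deactivated by its allylic pivalate and the iodoenone alkene by conjugation, so only C10=C16 reacts.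

Step 16
Reactants: 27 (10R,16R)-epoxide of 26
Product: 29 (2Z,6R)-6-hydroxy-6-[(3S,5aR,6S)-9-iodo-3,5a,6-trimethyl-8-oxo-1,3,4,5,5a,6,7,8-octahydro-2-benzoxepin-3-yl]-3-methylhex-2-en-1-yl 2,2-dimethylpropanoate, via hydroxy epoxide 28 (not isolated)
Conditions: DDQ, CH2Cl2–pH 7 buffer, 0 °C; then (+)-camphorsulfonic acid (10 mol %), CH2Cl2, 0 °C
Reagents that add atoms: none
Why: Oxidative cleavage of the 4-methoxybenzyl ether frees the C8 hydroxyl, which opens the protonated epoxide at the tertiary carbon C10 in a 7-exo-tet closure; ring-size and Markovnikov preferences coincide. Inversion at C10 gives 10S and retention at C16 gives the 16R carbinol.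

Step 17
Reactants: 29 oxepane-fused iodoenone with free C16 hydroxyl
Product: 30 (2Z,6R)-6-hydroxy-6-[(3S,5aR,6S,8R)-8-hydroxy-9-iodo-3,5a,6-trimethyl-1,3,4,5,5a,6,7,8-octahydro-2-benzoxepin-3-yl]-3-methylhex-2-en-1-yl 2,2-dimethylpropanoate
Conditions: NaBH4, CeCl3·7H2O, MeOH, −40 °C
Reagents that add atoms: none
Why: Luche 1,2-reduction; axial delivery of hydride on the face opposite the axial C15 methyl should give the 4R alcohol, cis to both methyls. The C–I bond and the pivalate are not reduced.

Step 18
Reactants: 30 (4R,16R)-diol
Product: 31 4,16-bis(triethylsilyl) ether of 30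
Conditions: Et3SiOTf (2.5 equiv), 2,6-lutidine, CH2Cl2, −78 → 0 °C
Reagents that add atoms: triethylsilyl trifluoromethanesulfonate, CC[Si](CC)(CC)OS(=O)(=O)C(F)(F)F
Why: Silylation of both secondary hydroxyls in one operation; the C16 ether prevents attack on the later C20/C23 epoxide and both groups are removed together at the end.

Step 19
Reactants: 31 4,16-bis(triethylsilyl) ether pivalate
Product: 32 (Z)-allylic alcohol: 31 with the pivalate replaced by a free C24 hydroxyl
Conditions: i-Bu2AlH (2.5 equiv), CH2Cl2, −78 °C
Reagents that add atoms: none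
Why: Reductive cleavage of the pivalate at low temperature; the alkenyl iodide, silyl ethers and oxepane are inert to the hydride.

Step 20
Reactants: 32 (Z)-allylic alcohol
Product: 33 (20R,23S)-epoxy alcohol: 32 with a (2S,3R)-3-methyloxiran-2-ylmethanol terminus
Conditions: Ti(OiPr)4, L-(+)-diethyl tartrate, t-BuOOH, 4 Å sieves, CH2Cl2, −20 °C
Reagents that add atoms: tert-butyl hydroperoxide, CC(C)(C)OO
Why: Sharpless asymmetric epoxidation; only the alkene of the free allylic alcohol reacts, and L-(+)-tartrate delivers oxygen in the (2S,3R) sense established for Z-allylic alcohols of the nerol type, independent of the remote stereocentres.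

Step 21
Reactants: 33 (20R,23S)-epoxy alcohol
Product: 34 (20R,23R)-epoxy aldehyde: 33 with C24 as the aldehyde
Conditions: Dess–Martin periodinane, NaHCO3, CH2Cl2, 0 °C
Reagents that add atoms: none
Why: Buffered Dess–Martin oxidation of a 2,3-epoxy alcohol to the epoxy aldehyde; the aldehyde is used crude. The descriptor at C23 changes only because the priorities change.

Step 22
Reactants: 34 (20R,23R)-epoxy aldehyde
Product: 35 macrocyclic C24 carbinol (C24 epimers): the target skeleton with C4 and C16 as triethylsilyl ethers and C24–OH
Conditions: CrCl2 (15 equiv), NiCl2 (0.2 equiv), DMSO–THF, 25 °C, 0.003 M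
Reagents that add atoms: none
Why: Intramolecular Nozaki–Hiyama–Kishi reaction; zerovalent nickel inserts into C6–I, and transmetalation gives a non-basic alkenylchromium that adds only to the aldehyde. High dilution favours the twelve-membered carbocycle, and both C24 epimers converge in step 23.

Step 23
Reactants: 35 macrocyclic C24 carbinol
Product: 36 4,16-bis(triethylsilyl) ether of the target
Conditions: Dess–Martin periodinane, NaHCO3, CH2Cl2, 0 → 25 °C
Reagents that add atoms: none
Why: Dess–Martin oxidation of the allylic, epoxide-flanked carbinol to the C24 ketone under buffered conditions that leave the epoxide and silyl ethers intact.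

Step 24
Reactants: 36 4,16-bis(triethylsilyl) ether of the target
Product: 37 target CNP0316768.3, (2S,4R,10S,14R,16R,20R,23R)
Conditions: HF·pyridine, pyridine, THF, 0 °C
Reagents that add atoms: none
Why: Fluoride-mediated removal of both triethylsilyl ethers; buffering with pyridine avoids acid-triggered attack of the freed C16 hydroxyl on C20 and base-triggered damage to the epoxy ketone.

## Compound list

1 | methyl 4-chloro-3-oxobutanoate | COC(=O)CC(=O)CCl | starting material
2 | (4-methoxyphenyl)methanol | COc1ccc(CO)cc1 | starting material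
3 | methyl 4-[(4-methoxybenzyl)oxy]-3-oxobutanoate | COC(=O)CC(=O)COCc1ccc(OC)cc1 | intermediate
4 | iodomethane | CI | starting material
5 | methyl 4-[(4-methoxybenzyl)oxy]-2-methyl-3-oxobutanoate (racemic, labile centre) | COC(=O)C(C)C(=O)COCc1ccc(OC)cc1 | intermediate
6 | (E)-pent-3-en-2-one | C/C=C/C(C)=O | starting material
7 | methyl (2R,3S)-2-{[(4-methoxybenzyl)oxy]acetyl}-2,3-dimethyl-5-oxohexanoate (Michael adduct, formed in the flask) | C[C@@H](CC(C)=O)[C@@](C)(C(=O)OC)C(=O)COCc1ccc(OC)cc1 | intermediate
8 | methyl (1R,6S)-2-hydroxy-2-{[(4-methoxybenzyl)oxy]methyl}-1,6-dimethyl-4-oxocyclohexane-1-carboxylate (ketol, either C2 epimer, formed in the flask) | C[C@H]1CC(=O)CC(O)(COCc2ccc(OC)cc2)[C@]1(C)C(=O)OC | intermediate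
9 | methyl (1R,6S)-2-{[(4-methoxybenzyl)oxy]methyl}-1,6-dimethyl-4-oxocyclohex-2-ene-1-carboxylate | C[C@H]1CC(=O)C=C(COCc2ccc(OC)cc2)[C@]1(C)C(=O)OC | intermediate
10 | (4R,5S)-4-(hydroxymethyl)-3-{[(4-methoxybenzyl)oxy]methyl}-4,5-dimethylcyclohex-2-en-1-ol (C1 epimers) | C[C@H]1CC(O)C=C(COCc2ccc(OC)cc2)[C@]1(C)CO | intermediate
11 | (1R,6S)-2-{[(4-methoxybenzyl)oxy]methyl}-1,6-dimethyl-4-oxocyclohex-2-ene-1-carbaldehyde | C[C@H]1CC(=O)C=C(COCc2ccc(OC)cc2)[C@]1(C)C=O | intermediate
12 | (4R,5S)-4-ethenyl-3-{[(4-methoxybenzyl)oxy]methyl}-4,5-dimethylcyclohex-2-en-1-one | C[C@H]1CC(=O)C=C(COCc2ccc(OC)cc2)[C@]1(C)C=C | intermediate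
13 | but-2-yn-1-ol | CC#CCO | starting material
14 | sodium 2,2-bis(2-methoxyethoxy)-3-methyl-2,5-dihydro-1,2-oxaaluminol-2-uide (cyclic Z-alkenylaluminate, formed in the flask) | CC1=CCO[Al-]1(OCCOC)OCCOC.[Na+] | intermediate
15 | (Z)-3-iodobut-2-en-1-ol | C/C(I)=C/CO | intermediate
16 | (Z)-3-iodobut-2-en-1-yl 2,2-dimethylpropanoate | C/C(I)=C/COC(=O)C(C)(C)C | intermediate
17 | pent-3-yn-1-ol | CC#CCCO | starting material
18 | 5-iodopent-2-yne | CC#CCCI | intermediate
19 | iodo(pent-3-yn-1-yl)zinc (formed in the flask) | CC#CCC[Zn]I | intermediate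
20 | (Z)-3-methyloct-2-en-6-yn-1-yl 2,2-dimethylpropanoate | CC#CCC/C(C)=C\COC(=O)C(C)(C)C | intermediate
21 | chlorobis(cyclopentadienyl)[(2E,6Z)-6-methyl-8-(pivaloyloxy)octa-2,6-dien-2-yl]zirconium (formed in the flask; cyclopentadienyl rings drawn σ-bonded) | C/C(=C\CC/C(C)=C\COC(=O)C(C)(C)C)[Zr](Cl)(C1C=CC=C1)C1C=CC=C1 | intermediate
22 | (2Z,6E)-7-iodo-3-methylocta-2,6-dien-1-yl 2,2-dimethylpropanoate | C/C(I)=C\CC/C(C)=C\COC(=O)C(C)(C)C | intermediate
23 | 9-{2-[(1R,6S)-4-(9-borabicyclo[3.3.1]nonan-9-yloxy)-2-{[(4-methoxybenzyl)oxy]methyl}-1,6-dimethylcyclohex-2-en-1-yl]ethyl}-9-borabicyclo[3.3.1]nonane (C4 epimers, formed in the flask) | C[C@H]1CC(OB2C3CCCC2CCC3)C=C(COCc2ccc(OC)cc2)[C@]1(C)CCB1C2CCCC1CCC2 | intermediate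
24 | (2Z,6E)-9-[(1R,6S)-4-hydroxy-2-{[(4-methoxybenzyl)oxy]methyl}-1,6-dimethylcyclohex-2-en-1-yl]-3,7-dimethylnona-2,6-dien-1-yl 2,2-dimethylpropanoate (C4 epimers) | C[C@H]1CC(O)C=C(COCc2ccc(OC)cc2)[C@]1(C)CC/C(C)=C/CC/C(C)=C\COC(=O)C(C)(C)C | intermediate
25 | (2Z,6E)-9-[(1R,6S)-2-{[(4-methoxybenzyl)oxy]methyl}-1,6-dimethyl-4-oxocyclohex-2-en-1-yl]-3,7-dimethylnona-2,6-dien-1-yl 2,2-dimethylpropanoate | C[C@H]1CC(=O)C=C(COCc2ccc(OC)cc2)[C@]1(C)CC/C(C)=C/CC/C(C)=C\COC(=O)C(C)(C)C | intermediate
26 | (2Z,6E)-9-[(1R,6S)-3-iodo-2-{[(4-methoxybenzyl)oxy]methyl}-1,6-dimethyl-4-oxocyclohex-2-en-1-yl]-3,7-dimethylnona-2,6-dien-1-yl 2,2-dimethylpropanoate | C[C@H]1CC(=O)C(I)=C(COCc2ccc(OC)cc2)[C@]1(C)CC/C(C)=C/CC/C(C)=C\COC(=O)C(C)(C)C | intermediate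
27 | (Z)-5-[(2R,3R)-3-{2-[(1R,6S)-3-iodo-2-{[(4-methoxybenzyl)oxy]methyl}-1,6-dimethyl-4-oxocyclohex-2-en-1-yl]ethyl}-3-methyloxiran-2-yl]-3-methylpent-2-en-1-yl 2,2-dimethylpropanoate ((10R,16R)-epoxide) | C[C@H]1CC(=O)C(I)=C(COCc2ccc(OC)cc2)[C@]1(C)CC[C@@]1(C)O[C@@H]1CC/C(C)=C\COC(=O)C(C)(C)C | intermediate
28 | (Z)-5-[(2R,3R)-3-{2-[(1R,6S)-2-(hydroxymethyl)-3-iodo-1,6-dimethyl-4-oxocyclohex-2-en-1-yl]ethyl}-3-methyloxiran-2-yl]-3-methylpent-2-en-1-yl 2,2-dimethylpropanoate (formed in the flask) | C[C@H]1CC(=O)C(I)=C(CO)[C@]1(C)CC[C@@]1(C)O[C@@H]1CC/C(C)=C\COC(=O)C(C)(C)C | intermediate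
29 | (2Z,6R)-6-hydroxy-6-[(3S,5aR,6S)-9-iodo-3,5a,6-trimethyl-8-oxo-1,3,4,5,5a,6,7,8-octahydro-2-benzoxepin-3-yl]-3-methylhex-2-en-1-yl 2,2-dimethylpropanoate (target locants 2S,10S,14R,16R) | C[C@H]1CC(=O)C(I)=C2CO[C@@](C)(CC[C@@]21C)[C@H](O)CC/C(C)=C\COC(=O)C(C)(C)C | intermediate
30 | (2Z,6R)-6-hydroxy-6-[(3S,5aR,6S,8R)-8-hydroxy-9-iodo-3,5a,6-trimethyl-1,3,4,5,5a,6,7,8-octahydro-2-benzoxepin-3-yl]-3-methylhex-2-en-1-yl 2,2-dimethylpropanoate (target locants 2S,4R,10S,14R,16R) | C[C@H]1C[C@@H](O)C(I)=C2CO[C@@](C)(CC[C@@]21C)[C@H](O)CC/C(C)=C\COC(=O)C(C)(C)C | intermediate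
31 | 4,16-bis(triethylsilyl) ether of 30 | C[C@H]1C[C@@H](O[Si](CC)(CC)CC)C(I)=C2CO[C@@](C)(CC[C@@]21C)[C@H](O[Si](CC)(CC)CC)CC/C(C)=C\COC(=O)C(C)(C)C | intermediate
32 | (2Z,6R)-6-[(3S,5aR,6S,8R)-9-iodo-3,5a,6-trimethyl-8-(triethylsilyloxy)-1,3,4,5,5a,6,7,8-octahydro-2-benzoxepin-3-yl]-3-methyl-6-(triethylsilyloxy)hex-2-en-1-ol | C[C@H]1C[C@@H](O[Si](CC)(CC)CC)C(I)=C2CO[C@@](C)(CC[C@@]21C)[C@H](O[Si](CC)(CC)CC)CC/C(C)=C\CO | intermediate
33 | (20R,23S)-epoxy alcohol: {(2S,3R)-3-[(3R)-3-(benzoxepinyl as in 32)-3-(triethylsilyloxy)propyl]-3-methyloxiran-2-yl}methanol | C[C@H]1C[C@@H](O[Si](CC)(CC)CC)C(I)=C2CO[C@@](C)(CC[C@@]21C)[C@H](O[Si](CC)(CC)CC)CC[C@@]1(C)O[C@H]1CO | intermediate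
34 | (20R,23R)-epoxy aldehyde: (2R,3R)-3-[(3R)-3-(benzoxepinyl as in 32)-3-(triethylsilyloxy)propyl]-3-methyloxirane-2-carbaldehyde | C[C@H]1C[C@@H](O[Si](CC)(CC)CC)C(I)=C2CO[C@@](C)(CC[C@@]21C)[C@H](O[Si](CC)(CC)CC)CC[C@@]1(C)O[C@H]1C=O | intermediate
35 | macrocyclic carbinol, (2S,4R,10S,14R,16R,20R,23S), C24 epimers: target skeleton with C4–OSiEt3, C16–OSiEt3 and C24–OH | C[C@H]1C[C@@H](O[Si](CC)(CC)CC)C2=C3CO[C@@](C)(CC[C@@]31C)[C@H](O[Si](CC)(CC)CC)CC[C@@]1(C)O[C@H]1C2O | intermediate
36 | 4,16-bis(triethylsilyl) ether of the target, (2S,4R,10S,14R,16R,20R,23R) | C[C@H]1C[C@@H](O[Si](CC)(CC)CC)C2=C3CO[C@@](C)(CC[C@@]31C)[C@H](O[Si](CC)(CC)CC)CC[C@@]1(C)O[C@H]1C2=O | intermediate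
37 | CNP0316768.3: (2S,4R,10S,14R,16R,20R,23R)-4,16-dihydroxy-20,23-epoxy-8,10-oxa-bridged bicyclo[9.3.1]pentadec-6-en-24-one with methyls on C2, C10, C14 and C20 | C[C@H]1C[C@@H](O)C2=C3CO[C@@](C)(CC[C@@]31C)[C@H](O)CC[C@@]1(C)O[C@H]1C2=O | target

## Step count and least certain steps

Total: 24 steps. Longest linear sequence: 19 steps (steps 1–6 and 12–24, from 1 to 37). The side-chain iodide 22 takes 5 steps (steps 7–11), with a longest branch of 4.

**Step 3 (key step).** The most likely failure is insufficient facial discrimination at C14. The acyclic keto ester can present either enol geometry to the iminium ion, so the trans-dimethyl epimer would co-form; slow ring closure would also leave room for retro-Michael erosion. The fallback separates the two events and changes the activation mode. Starting from 5 and 6, the Michael addition is run under a 6'-hydroxy cinchona alkaloid ether as bifunctional Brønsted base and hydrogen-bond donor, which activates the keto ester and not the enone. The adduct 7 is isolated and its diastereomer purified, and ring A is then closed with pyrrolidinium acetate (enamine aldol condensation), returning to the route at 9. No new compound is involved.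

**Step 22.** The most likely failure is consumption of the epoxy aldehyde by electron transfer from divalent chromium (reductive epoxide opening), or protodeiodination, because ring closure at the doubly flanked C6 is slow. The fallback carries the alkene through the macrocyclisation and installs the epoxide last. Starting from 32, MnO2 gives the (Z)-enal F1. The same CrCl2/NiCl2 cyclisation gives the macrocyclic bis-allylic alcohol F2. Dess–Martin oxidation gives the cross-conjugated dienone F3. Weitz–Scheffer epoxidation (t-BuOOH, DBU) of the less hindered C20=C23 enone returns to the route at 36. Stereocontrol of the epoxide then rests on the macrocycle and not on a reagent.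

**Step 16.** The most likely failure is hydride shift or elimination from a cation-like C10, or partial loss of configuration there, because a seven-membered closure is slower than the usual five- or six-membered ones. The fallback forms the ether from the other side (O9–C8). Starting from 27, acid-catalysed hydrolysis in aqueous THF opens the epoxide at C10 with inversion to the (10S,16R)-diol F4. DDQ gives the triol F5. Selective sulfonylation of the primary allylic C8 hydroxyl (MsCl, 2,4,6-collidine) gives the mesylate F6. NaH then closes the oxepane by attack of the tertiary C10 alkoxide (7-exo-tet), returning to the route at 29.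

**Step 17.** The most likely failure is hydride approach from the wrong face, because the bias exerted by the remote axial C15 methyl against the oxepane arm is modest; reagent control with the (S)-oxazaborolidine of the Corey–Bakshi–Shibata reduction would be tried first. The fallback corrects the centre by inversion. Starting from 29, the reduction gives the (4S)-alcohol F7. Mitsunobu reaction (4-nitrobenzoic acid, PPh3, diisopropyl azodicarboxylate) at the allylic C4 only (C16 is neopentyl-like and inert) gives the (4R)-4-nitrobenzoate F8. Methanolysis (K2CO3, MeOH, 0 °C) returns to the route at 30.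

**Step 6.** The most likely failure is attack of the basic ylide on the enone (γ-deprotonation or methylenation) or deformylation of the vinylogous β-dicarbonyl aldehyde. The fallback masks the ketone first. Starting from 9, Me3SiOCH2CH2OSiMe3 with catalytic Me3SiOTf at −78 °C gives the dioxolane ester F9. LiAlH4 gives the alcohol F10. Dess–Martin oxidation gives the aldehyde F11. Wittig methylenation gives the vinyl ketal F12. Pyridinium 4-toluenesulfonate in aqueous acetone releases the enone, returning to the route at 12.

## Further compounds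

F0 | step 3 | none | none
F1 | step 22 | (2Z,6R)-6-[(3S,5aR,6S,8R)-9-iodo-3,5a,6-trimethyl-8-(triethylsilyloxy)-1,3,4,5,5a,6,7,8-octahydro-2-benzoxepin-3-yl]-3-methyl-6-(triethylsilyloxy)hex-2-enal | C[C@H]1C[C@@H](O[Si](CC)(CC)CC)C(I)=C2CO[C@@](C)(CC[C@@]21C)[C@H](O[Si](CC)(CC)CC)CC/C(C)=C\C=O
F2 | step 22 | macrocyclic bis-allylic alcohol: 35 with a (Z)-C20=C23 alkene in place of the epoxide (C24 epimers) | C[C@H]1C[C@@H](O[Si](CC)(CC)CC)C2=C3CO[C@@](C)(CC[C@@]31C)[C@H](O[Si](CC)(CC)CC)CC/C(C)=C\C2O
F3 | step 22 | macrocyclic cross-conjugated dienone: 36 with a (Z)-C20=C23 alkene in place of the epoxide | C[C@H]1C[C@@H](O[Si](CC)(CC)CC)C2=C3CO[C@@](C)(CC[C@@]31C)[C@H](O[Si](CC)(CC)CC)CC/C(C)=C\C2=O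
F4 | step 16 | (10S,16R)-diol from hydrolysis of 27 (4-methoxybenzyl ether retained) | C[C@H]1CC(=O)C(I)=C(COCc2ccc(OC)cc2)[C@]1(C)CC[C@](C)(O)[C@H](O)CC/C(C)=C\COC(=O)C(C)(C)C
F5 | step 16 | (10S,16R)-triol with free C8 hydroxyl | C[C@H]1CC(=O)C(I)=C(CO)[C@]1(C)CC[C@](C)(O)[C@H](O)CC/C(C)=C\COC(=O)C(C)(C)C
F6 | step 16 | C8 methanesulfonate of the (10S,16R)-triol | C[C@H]1CC(=O)C(I)=C(COS(C)(=O)=O)[C@]1(C)CC[C@](C)(O)[C@H](O)CC/C(C)=C\COC(=O)C(C)(C)C
F7 | step 17 | (4S)-epimer of 30 | C[C@H]1C[C@H](O)C(I)=C2CO[C@@](C)(CC[C@@]21C)[C@H](O)CC/C(C)=C\COC(=O)C(C)(C)C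
F8 | step 17 | (4R)-4-nitrobenzoate of 30 | C[C@H]1C[C@@H](OC(=O)c3ccc(cc3)[N+](=O)[O-])C(I)=C2CO[C@@](C)(CC[C@@]21C)[C@H](O)CC/C(C)=C\COC(=O)C(C)(C)C
F9 | step 6 | ethylene ketal of 9 (1,4-dioxaspiro[4.5]dec-6-ene methyl ester) | C[C@H]1CC2(OCCO2)C=C(COCc2ccc(OC)cc2)[C@]1(C)C(=O)OC
F10 | step 6 | ethylene ketal primary alcohol | C[C@H]1CC2(OCCO2)C=C(COCc2ccc(OC)cc2)[C@]1(C)CO
F11 | step 6 | ethylene ketal aldehyde | C[C@H]1CC2(OCCO2)C=C(COCc2ccc(OC)cc2)[C@]1(C)C=O
F12 | step 6 | ethylene ketal of 12 | C[C@H]1CC2(OCCO2)C=C(COCc2ccc(OC)cc2)[C@]1(C)C=C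
A1 | alternative 1 | benzo-fused eleven-membered ether phenol with 2-bromoethyl arm on C10 (silyl ethers at C16 and C24) | Cc1cc(O)c2c(c1C)CO[C@@](C)(CCBr)[C@H](O[Si](C)(C)C(C)(C)C)CC/C(C)=C\[C@@H]2O[Si](CC)(CC)CC
A2 | alternative 1 | tricyclic cross-conjugated cyclohexa-2,5-dienone from para-alkylation | CC1=CC(=O)C2=C3CO[C@@](C)(CC[C@@]31C)[C@H](O[Si](C)(C)C(C)(C)C)CC/C(C)=C\[C@@H]2O[Si](CC)(CC)CC
A3 | alternative 2 | 2-methylcyclohex-2-en-1-one | CC1=CCCCC1=O
A4 | alternative 2 | trimethylaluminium | C[Al](C)C
A5 | alternative 2 | 3-iodoprop-1-ene | C=CCI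
A6 | alternative 2 | (2R,3S)-2,3-dimethyl-2-(prop-2-en-1-yl)cyclohexan-1-one | C[C@H]1CCCC(=O)[C@]1(C)CC=C
A7 | alternative 3 | cis-4-[2-(tert-butyldimethylsilyloxy)ethyl]-4,5-dimethylcyclohex-2-en-1-one | C[C@H]1CC(=O)C=C[C@]1(C)CCO[Si](C)(C)C(C)(C)C
A8 | alternative 3 | 1,3-dioxol-2-one | O=C1OC=CO1
A9 | alternative 3 | cis-fused cyclobutane carbonate photoadduct | C[C@H]1CC(=O)[C@@H]2[C@H]3OC(=O)O[C@H]3[C@@H]2[C@]1(C)CCO[Si](C)(C)C(C)(C)C
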